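## Retrosynthetic overview

- **Numbering:** C1 (NH2, CO2H), C2 (O-octanoyl), C3 (OH, Ph), C4, C5. NH2 and the C3-OH lie on one face (amine face). CO2H, the octanoate and Ph lie on the other (carboxyl face).
- **Feature the plan rests on:** N–C1(CO2H)–C5–C4 is the backbone of a homoserine activated at its gamma carbon, and C2–C3–Ph is phenylacetaldehyde. The cyclopentane therefore opens at C3–C4 and C1–C2.
- **Late disconnections:** first the octanoate (acylation of the secondary C2-OH next to the tertiary C3-OH, under Cbz/benzyl protection), then the C3-OH (retentive enzymatic C–H hydroxylation of the free amino acid).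
- **Ring order:** the cyclopentane is the only ring built. A pyridoxal 5'-phosphate (PLP) enzyme closes it in step 1 by gamma-substitution (C3–C4) followed by aldol (C1–C2), and sets C1, C2 and C3.

Key step: step 1

Assumption: neither biocatalyst is a catalogue item. Both are taken to be accessible by expression in E. coli and screening of homologues from fungal amino acid gene clusters, and each step uses the variant that gives the stereoisomer drawn.

## Route

Step 1
Reactants: 1 O-acetyl-L-homoserine; 2 phenylacetaldehyde
Product: 5 (1S,2S,3R)-1-amino-2-hydroxy-3-phenylcyclopentane-1-carboxylic acid, via PLP-bound vinylglycine ketimine 3 (not isolated), via PLP-bound quinonoid of the gamma-adduct 4 (not isolated)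
Conditions: recombinant PLP-dependent gamma-replacement/aldol cyclase (E. coli lysate or purified protein), PLP (cat.), K2HPO4/KH2PO4 buffer pH 7.5–8, 5% DMSO, 30 °C, 2 fed slowly by syringe pump; protein removal, cation-exchange isolation
Reagents that add atoms: none
Why: 1 forms the external aldimine with PLP, and loss of the alpha proton, tautomerisation to the ketimine and loss of a C5 proton expel acetate to give 3, a conjugate acceptor at C4, to which the enol of 2 adds through its benzylic carbon (C3–C4). Protonation of the resulting enamine at C5 and removal of a proton from the cofactor CH2 give quinonoid 4, whose carbanion at C1 attacks the tethered aldehyde carbon C2 in a 5-(enolexo)-exo-trig aldol that closes the cyclopentane, before transimination to the active-site lysine releases 5. The closest known reaction type is the PLP-dependent gamma-replacement of O-acylhomoserines with carbon nucleophiles, which members of this enzyme family are known to extend by this kind of intramolecular aldol to 2-hydroxy-1-aminocyclopentanecarboxylic acids. All three stereocentres are set by the protein: C3 by the enol face held against C4, C2 by the aldehyde face turned toward C1 and its general acid, and C1 by the open face of the planar quinonoid, where the original centre of 1 has been erased and the new bond must form on the face opposite to the departed alpha proton, away from the lysine that took it. The step needs C- over O-alkylation of the enol, ring closure ahead of protonation at C1 and release, and OH and Ph both on the carboxyl face; the phenyl-conjugated, abundant and soft enol of 2 and the three-atom tether C3–C4–C5 that holds the aldehyde within reach of C1 secure the first two, and the choice of enzyme secures the third. C3 can epimerise only while C2 is still an aldehyde, so the aldol also locks that centre.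

Step 2
Reactants: 5 (1S,2S,3R)-1-amino-2-hydroxy-3-phenylcyclopentane-1-carboxylic acid
Product: 6 (1S,2R,3S)-1-amino-2,3-dihydroxy-3-phenylcyclopentane-1-carboxylic acid
Conditions: recombinant 2-oxoglutarate-dependent non-heme iron oxygenase (clarified lysate), disodium 2-oxoglutarate (1.5 equiv), (NH4)2Fe(SO4)2·6H2O (cat.), sodium ascorbate (0.2 equiv), air, HEPES buffer pH 7.5, 25 °C; cation-exchange isolation
Reagents that add atoms: dioxygen, O=O
Why: Oxygenases of this class hold free alpha-amino acids by the ammonium carboxylate head group and hydroxylate C(sp3)–H bonds by hydrogen abstraction with a tetravalent iron-oxo species and hydroxyl rebound on the same face, so the weakest C–H bond of 5, the tertiary benzylic C3–H on the amine face, should be replaced by OH with retention (the descriptors become 2R,3S only through changed priorities); the step stands before acylation because the enzyme needs the free head group and because an octanoyl chain would offer many competing C–H bonds to any oxidant.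

Step 3
Reactants: 6 (1S,2R,3S)-1-amino-2,3-dihydroxy-3-phenylcyclopentane-1-carboxylic acid
Product: 7 (1S,2R,3S)-1-(benzyloxycarbonylamino)-2,3-dihydroxy-3-phenylcyclopentane-1-carboxylic acid
Conditions: CbzCl, NaHCO3, dioxane/H2O, 0 °C to rt; acidic work-up
Reagents that add atoms: benzyl chloroformate, O=C(Cl)OCc1ccccc1
Why: Under Schotten–Baumann conditions the amine is the only competent nucleophile toward the chloroformate, the two hydroxyl groups stay free in aqueous bicarbonate, and no stereocentre is touched.

Step 4
Reactants: 7 (1S,2R,3S)-1-(benzyloxycarbonylamino)-2,3-dihydroxy-3-phenylcyclopentane-1-carboxylic acid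
Product: 8 benzyl (1S,2R,3S)-1-(benzyloxycarbonylamino)-2,3-dihydroxy-3-phenylcyclopentane-1-carboxylate
Conditions: BnBr, KHCO3, DMF, rt
Reagents that add atoms: benzyl bromide, BrCc1ccccc1
Why: SN2 O-alkylation of the carboxylate makes the ester without activating the hindered carboxyl group, which could otherwise be captured by the cis C2-OH as a beta-lactone, and bicarbonate is too weak to deprotonate the alcohols or the carbamate.

Step 5
Reactants: 8 benzyl (1S,2R,3S)-1-(benzyloxycarbonylamino)-2,3-dihydroxy-3-phenylcyclopentane-1-carboxylate; 9 octanoyl chloride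
Product: 10 benzyl (1S,2R,3S)-1-(benzyloxycarbonylamino)-3-hydroxy-2-(octanoyloxy)-3-phenylcyclopentane-1-carboxylate
Conditions: pyridine (3 equiv), DMAP (cat.), CH2Cl2, 0 °C to rt
Reagents that add atoms: none
Why: DMAP-catalysed acylation should take the secondary C2-OH in preference to the tertiary benzylic C3-OH and the non-nucleophilic carbamate N–H; the C2–O bond is not broken, so the configuration holds, and the quaternary C1 rules out later beta-elimination of the ester.

Step 6
Reactants: 10 benzyl (1S,2R,3S)-1-(benzyloxycarbonylamino)-3-hydroxy-2-(octanoyloxy)-3-phenylcyclopentane-1-carboxylate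
Product: 11 fusarilin A
Conditions: H2 (1 atm), 10% Pd/C, EtOAc/EtOH, rt
Reagents that add atoms: none
Why: Neutral hydrogenolysis removes the benzyl ester and the Cbz group in one operation without acid or base, so the octanoate and the hindered tertiary benzylic alcohol (slow to hydrogenolyse without acid) should survive, and the freed amine is trans to the octanoate on the five-membered ring, so an O-to-N acyl shift through a trans-fused bicyclic intermediate is not expected.

## Compound list

1 | O-acetyl-L-homoserine, (2S)-4-acetoxy-2-aminobutanoic acid | CC(=O)OCC[C@H](N)C(=O)O | starting material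
2 | phenylacetaldehyde | O=CCc1ccccc1 | starting material
3 | PLP-bound vinylglycine ketimine, 2-iminobut-3-enoic acid with the imine nitrogen on the CH2 of the reduced cofactor | C=CC(=NCc1c(COP(=O)(O)O)cnc(C)c1O)C(=O)O | intermediate
4 | PLP-bound quinonoid of (5R)-2-amino-6-oxo-5-phenylhexanoic acid (gamma-adduct, carbanion equivalent at C1) | OC(=O)C(CC[C@@H](C=O)c1ccccc1)=NC=C1C(COP(=O)(O)O)=CNC(C)=C1O | intermediate
5 | (1S,2S,3R)-1-amino-2-hydroxy-3-phenylcyclopentane-1-carboxylic acid (OH and Ph on the carboxyl face, C3–H on the amine face) | O[C@@H]1[C@](N)(C(=O)O)CC[C@@H]1c2ccccc2 | intermediate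
6 | (1S,2R,3S)-1-amino-2,3-dihydroxy-3-phenylcyclopentane-1-carboxylic acid (C3-OH on the amine face) | O[C@@H]1[C@](N)(C(=O)O)CC[C@]1(O)c2ccccc2 | intermediate
7 | (1S,2R,3S)-1-(benzyloxycarbonylamino)-2,3-dihydroxy-3-phenylcyclopentane-1-carboxylic acid | O[C@@H]1[C@](NC(=O)OCc3ccccc3)(C(=O)O)CC[C@]1(O)c2ccccc2 | intermediate
8 | benzyl (1S,2R,3S)-1-(benzyloxycarbonylamino)-2,3-dihydroxy-3-phenylcyclopentane-1-carboxylate | O[C@@H]1[C@](NC(=O)OCc3ccccc3)(C(=O)OCc4ccccc4)CC[C@]1(O)c2ccccc2 | intermediate
9 | octanoyl chloride | CCCCCCCC(=O)Cl | starting material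
10 | benzyl (1S,2R,3S)-1-(benzyloxycarbonylamino)-3-hydroxy-2-(octanoyloxy)-3-phenylcyclopentane-1-carboxylate | CCCCCCCC(=O)O[C@@H]1[C@](NC(=O)OCc2ccccc2)(C(=O)OCc3ccccc3)CC[C@]1(O)c4ccccc4 | intermediate
11 | fusarilin A, (1S,2R,3S)-1-amino-3-hydroxy-2-(octanoyloxy)-3-phenylcyclopentane-1-carboxylic acid | CCCCCCCC(=O)O[C@@H]1[C@](N)(C(=O)O)CC[C@]1(O)c1ccccc1 | target

## Step count and risks

Total step count: 6. Longest linear sequence: 6 steps (from 1 or 2 to 11).

### Step 1

**Risk.** With the aryl donor the pocket may control the faces at C2 and C3 poorly. It may also protonate C1 and release the chain before the aldol.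

**Fallback.** It sets out from 1 and 2, comes back at 8 and bypasses steps 2 to 4. Only the ring and C1 are asked of the enzyme. C3 and C2 are reset chemically through the C2 ketone, which can enolise only toward C3 because C1 is quaternary. The most active homologue, whatever its C2/C3 selectivity, joins 1 and 2 to (1S)-1-amino-2-hydroxy-3-phenylcyclopentane-1-carboxylic acid as an epimer mixture F1. CbzCl/NaHCO3 gives the N-Cbz acid F2, and BnBr/KHCO3 gives its benzyl ester F3. Dess–Martin periodinane in CH2Cl2 brings all epimers together in the 2-oxo ester F4. TBSOTf/Et3N gives the only possible silyl enol ether F5. Rubottom oxidation with mCPBA/NaHCO3 should be steered to the amine face by hydrogen bonding of the peracid to the allylic carbamate N–H, giving the 3-silyloxy ketone F6. HF·pyridine then frees the tertiary alpha-hydroxy ketone F7. Hydroxyl-directed reduction with Me4NBH(OAc)3 in MeCN/AcOH delivers hydride from the face of the C3-OH. That face is also the one away from Ph and the ester, so the trans-diol 8 should result.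

### Step 2

**Risk.** No oxygenase variant may accept the quaternary amino acid. Hydrogen abstraction may also be followed by desaturation, or take place at C4 or on the arene.

**Fallback.** It sets out from 5 and comes back at 6. It uses stereoretentive oxygen insertion by a dioxirane on a protected substrate that carries no long alkyl chain. CF3CO2Et/Et3N in MeOH gives the N-trifluoroacetyl acid F8. MeI/KHCO3 in DMF gives the methyl ester F9, and Ac2O/DMAP/pyridine gives the C2 acetate F10. All three groups are electron-poor, and an amide N–H resists the N-oxidation that a carbamate N–H can suffer. Methyl(trifluoromethyl)dioxirane in CH2Cl2/1,1,1-trifluoroacetone at −20 to 0 °C should insert oxygen in a concerted way into the only tertiary and only benzylic C–H bond. The remaining doubt is how far the neighbouring acetoxy group deactivates that bond. The product is the tertiary alcohol F11. LiOH in THF/H2O removes acetate, trifluoroacetamide and methyl ester, and ion exchange gives 6.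

### Step 5

**Risk.** The C2-OH sits between two fully substituted carbons and on the face of Ph and the ester. Acylation may therefore be sluggish and lose its preference over the C3-OH.

**Fallback.** It sets out from 7 and 9, comes back at 11 and bypasses steps 4 to 6. The acyl group is delivered intramolecularly from the cis carboxyl group. Acid 7 with 9 and Et3N in THF at −10 °C gives the mixed carboxylic octanoic anhydride F12. On warming with catalytic DMAP the cis C2-OH should attack the unhindered octanoyl carbonyl through a six-membered cyclic intermediate. Attack at the inner carbonyl would need a beta-lactone, and the C3-OH on the other face cannot reach. The product is the N-Cbz O-octanoyl acid F13, and H2 over 10% Pd/C in EtOAc/EtOH gives 11.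

## Further compounds

F1 | step 1 | (1S)-1-amino-2-hydroxy-3-phenylcyclopentane-1-carboxylic acid, mixture of C2/C3 epimers | OC1[C@](N)(C(=O)O)CCC1c2ccccc2
F2 | step 1 | (1S)-1-(benzyloxycarbonylamino)-2-hydroxy-3-phenylcyclopentane-1-carboxylic acid, C2/C3 epimers | OC1[C@](NC(=O)OCc2ccccc2)(C(=O)O)CCC1c3ccccc3
F3 | step 1 | benzyl (1S)-1-(benzyloxycarbonylamino)-2-hydroxy-3-phenylcyclopentane-1-carboxylate, C2/C3 epimers | OC1[C@](NC(=O)OCc2ccccc2)(C(=O)OCc3ccccc3)CCC1c4ccccc4
F4 | step 1 | benzyl (1S)-1-(benzyloxycarbonylamino)-2-oxo-3-phenylcyclopentane-1-carboxylate, C3 labile | O=C1[C@](NC(=O)OCc2ccccc2)(C(=O)OCc3ccccc3)CCC1c4ccccc4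
F5 | step 1 | benzyl (1S)-1-(benzyloxycarbonylamino)-2-(tert-butyldimethylsilyloxy)-3-phenylcyclopent-2-ene-1-carboxylate | CC(C)(C)[Si](C)(C)OC=1[C@](NC(=O)OCc2ccccc2)(C(=O)OCc3ccccc3)CCC=1c4ccccc4
F6 | step 1 | benzyl (1S,3S)-1-(benzyloxycarbonylamino)-3-(tert-butyldimethylsilyloxy)-2-oxo-3-phenylcyclopentane-1-carboxylate | O=C1[C@](NC(=O)OCc2ccccc2)(C(=O)OCc3ccccc3)CC[C@]1(O[Si](C)(C)C(C)(C)C)c4ccccc4
F7 | step 1 | benzyl (1S,3S)-1-(benzyloxycarbonylamino)-3-hydroxy-2-oxo-3-phenylcyclopentane-1-carboxylate | O=C1[C@](NC(=O)OCc2ccccc2)(C(=O)OCc3ccccc3)CC[C@]1(O)c4ccccc4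
F8 | step 2 | (1S,2S,3R)-2-hydroxy-3-phenyl-1-(trifluoroacetylamino)cyclopentane-1-carboxylic acid | O[C@@H]1[C@](NC(=O)C(F)(F)F)(C(=O)O)CC[C@@H]1c2ccccc2
F9 | step 2 | methyl (1S,2S,3R)-2-hydroxy-3-phenyl-1-(trifluoroacetylamino)cyclopentane-1-carboxylate | O[C@@H]1[C@](NC(=O)C(F)(F)F)(C(=O)OC)CC[C@@H]1c2ccccc2
F10 | step 2 | methyl (1S,2S,3R)-2-acetoxy-3-phenyl-1-(trifluoroacetylamino)cyclopentane-1-carboxylate | CC(=O)O[C@@H]1[C@](NC(=O)C(F)(F)F)(C(=O)OC)CC[C@@H]1c2ccccc2
F11 | step 2 | methyl (1S,2R,3S)-2-acetoxy-3-hydroxy-3-phenyl-1-(trifluoroacetylamino)cyclopentane-1-carboxylate | CC(=O)O[C@@H]1[C@](NC(=O)C(F)(F)F)(C(=O)OC)CC[C@]1(O)c2ccccc2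
F12 | step 5 | mixed anhydride of 7 and octanoic acid | O[C@@H]1[C@](NC(=O)OCc2ccccc2)(C(=O)OC(=O)CCCCCCC)CC[C@]1(O)c3ccccc3
F13 | step 5 | (1S,2R,3S)-1-(benzyloxycarbonylamino)-3-hydroxy-2-(octanoyloxy)-3-phenylcyclopentane-1-carboxylic acid | CCCCCCCC(=O)O[C@@H]1[C@](NC(=O)OCc2ccccc2)(C(=O)O)CC[C@]1(O)c3ccccc3
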